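## Analysis of the target

The target 19 is a 3,4-disubstituted oxolane (O1, C2, C3, C4, C5). C3 carries an exocyclic secondary carbinol carbon bonded to ring A (4-hydroxy-3-methoxyphenyl), and C4 carries a CH2 group bonded to ring B (the same guaiacyl pattern). There are three contiguous stereocentres: C3 (R) and C4 (R), whose substituents are trans on the ring, and the carbinol carbon (R), which lies outside the ring and so is not controlled by ring conformation. The sensitive unit is the para-hydroxybenzylic alcohol: in acid it ionises towards a quinone methide (epimerisation, or capture by ring B to an aryltetralin), its C–O bond can be lost under forcing hydrogenation, and the free phenols are oxidised easily in base. C2 and C5 are plain CH2 groups, so the ring offers no handle, and the two arenes are identically substituted, so they can only be told apart by where and when they are introduced. The strategy rests on the chain carbinol carbon–C3–C4: once C5 is raised to the carbonyl level, a bond from the carbinol carbon to C4 gives a cyclopropane with ring A (donor) and the C5 carbonyl (acceptor) at the two ends of that bond. Such a bond is polarised for heterolysis, so an oxygen nucleophile can cut it, leaving oxygen on the carbinol carbon and hydrogen on C4. The cyclopropane itself comes from a carbene adding to a cinnamyl ester alkene, which closes the O1–C2–C3–C4–C5 ring as a lactone in the same event.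

## Retrosynthetic reasoning

Protecting groups. Target 19 is traced to its bis(benzyl ether) 18, so that the para-hydroxybenzylic alcohol appears only in a last, neutral hydrogenolysis. Compound 18 is traced to the silyl ether 17, because the carbinol must be capped while the ring is built; otherwise it would compete as a nucleophile in the ring closure.

O1–C5 bond. The oxolane 17 is opened at the ether bond to the 1,4-diol 16. Both carbons are primary, so the closure needs no stereocontrol, and either hydroxyl can be the one activated. The diol is traced to lactone 15, with C5 as the carbonyl. C5, not C2, is chosen because a carbonyl next to C4 gives C4 an acidic hydrogen and later serves as the acceptor of the cyclopropane.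

C4–CH2 bond to ring B. Lactone 15 is cut between C4 and the benzylic CH2, giving lactone 11 (which reacts through its lithium enolate 14) and bromide 13, itself one step from alcohol 12. The forward reaction is an enolate alkylation, which has to place the benzyl group trans to the bulky C3 substituent; that is also the thermodynamically preferred arrangement. Ring B is introduced only here, after the benzylic carbon of ring A has been capped. An electron-rich ring B four atoms away would otherwise intercept the activated benzylic carbon in a Friedel–Crafts ring closure.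

Carbinol C–O bond, with reconnection to C4. Silyl ether 11 comes from alcohol 10. In 10 the carbinol oxygen is removed and the carbinol carbon is joined to C4, which gives the cyclopropane-fused lactone 9. The gain is that the exocyclic stereocentre becomes a ring stereocentre of 9, so its configuration is tied to C3. The forward opening has to break only the bond between the two substituted termini (C1–C6 of 9), not C1–C5 or C5–C6, and it has to proceed with inversion.

C3–C4 and C4–carbinol carbon bonds. Bicycle 9 is cut at both bonds of the former carbene carbon, which leads to the (E)-cinnamyl diazoacetate 8. One catalytic step then sets the absolute configuration of C3 and closes both rings. The relative configuration of the benzylic carbon follows from the alkene geometry, and the ring fusion can only be cis.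

Precursor. Diazo ester 8 comes from bromoacetate 6 (through the N-alkylated hydrazide 7), and 6 is made from allylic alcohol 4 and acid bromide 5. Alcohol 4 comes from ester 3 by reduction, and 3 from acid 1 and two equivalents of halide 2. These are functional-group changes only, and the E geometry is bought with 1 rather than made.

## Alternatives that were turned down

Alternative 1: Tandem conjugate addition–alkylation on a chiral butenolide.
- Disconnection: the carbinol carbon–C3 bond and the C4–CH2 bond, both made in one pot on the menthyloxy butenolide A2.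
- Forward key step: the lithiated ring A dithiane A3 adds to the β-carbon of A2 anti to the menthyloxy group, and the lactone enolate is then trapped by bromide 13 anti to the new substituent, giving the trans,trans lactone A1.
- For it: it is highly convergent. Two C–C bonds and both ring stereocentres arise in one operation under dependable auxiliary control. On convergence and on step count to the carbon skeleton it is at least as good as the chosen route.
- Against it: the carbinol carbon arrives as a masked ketone, so the third stereocentre is not set. The thioketal has to be unmasked in the presence of two electron-rich arenes. The ketone must then be reduced stereoselectively next to an epimerisable centre. The acetal carbon must be reduced to CH2, with loss of a stoichiometric auxiliary.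
- Comparison: the chosen strategy offers a catalytic source of absolute configuration. Its carbinol oxygen is delivered by a substitution coupled to the ring stereocentre, not by a separate reduction.

Alternative 2: Radical closure of the C4–C5 bond.
- Disconnection: C4–C5.
- Forward key step: the selanylmethyl ether A5, an (E)-styrene, is converted under radical-chain reduction into an alkoxymethyl radical. This closes 5-exo on the proximal styrene carbon, and the benzylic radical next to ring B takes up hydrogen to give A4.
- For it: the oxolane forms at its final oxidation level, and A4 is two deprotections from the target. In endgame economy it is stronger than the chosen route. The carbinol carbon and C3 are fixed beforehand, and a styrene is a fast radical acceptor.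
- Against it: C4 is created under kinetic control in a chair-like transition state. This favours trans but not exclusively, and C4 cannot be corrected afterwards because it is not epimerisable in an oxolane. A5 needs a stereodefined 2-alkenyl-1-arylpropane-1,3-diol, that is, an aldol of a β,γ-unsaturated acyl unit prone to γ-reaction and conjugation. The method also consumes stoichiometric organotin and selenium.
- Comparison: the chosen route sets C4 by an enolate alkylation whose kinetic and thermodynamic preferences agree and which can be equilibrated if needed.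

Alternative 3: (3+2) cycloaddition of the parent carbonyl ylide.
- Disconnection: C2–C3 and C4–C5 together, a cycloreversion of the oxolane into a CH2–O–CH2 dipole and an alkene.
- Forward key step: fluoride-triggered desilylation of A8 releases the parent carbonyl ylide, which adds across the (E)-enoyl imide A7 (auxiliary enantiomer chosen for the (3R,4R) oxolane) to give A6.
- For it: it is the most direct ring construction. Both ring stereocentres form in one step, trans stereospecifically from the E-alkene, with all ring carbons at the final oxidation level. For the ring itself it is clearly shorter than the chosen route.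
- Against it: a small, short-lived, unstabilised ylide cannot be steered by chelation of the imide, since fluoride and Lewis acids are incompatible, so the face selectivity and hence the absolute configuration are doubtful. The CH2 between ring B and the alkene of A7 is benzylic and γ to the carbonyl, so basic fluoride may move the double bond into conjugation with ring B. A β-alkyl enoyl unit is a slow partner for this dipole. The acyl group of A6 must still be turned into the aryl carbinol through an aryl ketone and a stereoselective reduction.
- Comparison: the chosen route gives in exchange catalyst-derived absolute control and a carbinol configuration that is part of the same stereochemical chain.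

Key step: step 5

Remark on the chemistry: S-configured carboxamidates of this catalyst family are taken to give the (1R,5S) series of 3-oxabicyclo[3.1.0]hexan-2-ones from allylic diazoacetates. The 4R catalyst is therefore specified for the (1S,5R,6R) lactone 9; should the sense be the reverse for this substrate, the 4S catalyst is used with no other change.

## Route

Step 1
Reactants: 1 (E)-ferulic acid [(E)-3-(4-hydroxy-3-methoxyphenyl)prop-2-enoic acid]; 2 benzyl bromide
Product: 3 benzyl (E)-3-(4-benzyloxy-3-methoxyphenyl)prop-2-enoate
Conditions: BnBr (2.4 equiv), K2CO3, DMF, 60 °C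
Reagents that add atoms: benzyl bromide (second equivalent), BrCc1ccccc1
Why: Williamson ether synthesis and carboxylate O-alkylation in one operation: K2CO3 deprotonates both the phenol and the acid, one equivalent of 2 benzylates the phenoxide and a second equivalent benzylates the carboxylate. The E geometry of the commercial acid is carried through unchanged.

Step 2
Reactants: 3 benzyl (E)-3-(4-benzyloxy-3-methoxyphenyl)prop-2-enoate
Product: 4 (E)-3-(4-benzyloxy-3-methoxyphenyl)prop-2-en-1-ol
Conditions: iBu2AlH, CH2Cl2, −78 → 0 °C; aq. potassium sodium tartrate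
Reagents that add atoms: none
Why: Hydride reduction of a conjugated ester in the 1,2-sense to the allylic alcohol; the alkene and the aryl benzyl ether are inert and the ester benzyl group leaves as benzyl alcohol.

Step 3
Reactants: 4 (E)-3-(4-benzyloxy-3-methoxyphenyl)prop-2-en-1-ol; 5 bromoacetyl bromide
Product: 6 (E)-3-(4-benzyloxy-3-methoxyphenyl)prop-2-enyl bromoacetate
Conditions: NaHCO3, MeCN, 0 °C
Reagents that add atoms: none
Why: O-acylation of the primary allylic alcohol by the acid bromide; NaHCO3 removes HBr so that the electron-rich cinnamyl system is not ionised.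

Step 4
Reactants: 6 (E)-3-(4-benzyloxy-3-methoxyphenyl)prop-2-enyl bromoacetate
Product: 8 (E)-3-(4-benzyloxy-3-methoxyphenyl)prop-2-enyl diazoacetate, via N-alkylated ditosylhydrazide 7 (not isolated)
Conditions: TsNHNHTs, DBU, THF, 0 °C
Reagents that add atoms: N,N'-ditosylhydrazine, Cc1ccc(cc1)S(=O)(=O)NNS(=O)(=O)c1ccc(C)cc1
Why: Diazoacetate synthesis from a bromoacetate: the hydrazide anion is N-alkylated to 7, and DBU then expels two sulfinate ions in succession to leave the diazo group. The cold, basic conditions suit the acid-labile cinnamyl ester.

Step 5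
Reactants: 8 (E)-3-(4-benzyloxy-3-methoxyphenyl)prop-2-enyl diazoacetate
Product: 9 (1S,5R,6R)-6-(4-benzyloxy-3-methoxyphenyl)-3-oxabicyclo[3.1.0]hexan-2-one (ring A exo)
Conditions: Rh2(4R-MPPIM)4 (1 mol%; MPPIM = methyl 2-oxo-1-(3-phenylpropanoyl)imidazolidine-4-carboxylate), CH2Cl2, reflux, slow addition of 8 by syringe pump
Reagents that add atoms: none
Why: The divalent-rhodium carboxamidate takes up the diazo carbon, N2 leaves, and an electrophilic rhodium-bound carbene results. The carbene carbon adds to the tethered E-alkene in a concerted, asynchronous (2+1) cycloaddition, bonding to the alkene carbon nearer the ester oxygen (C1–C5 of 9, the future C3–C4 bond) and to the benzylic carbon (C1–C6, the temporary bond from C4 to the carbinol carbon). The closest known reaction type is the enantioselective intramolecular cyclopropanation of allylic diazoacetates, E-cinnamyl esters included, by chiral divalent-rhodium carboxamidates. The five-membered lactone closes in the exo mode when the carbene carbon bonds to the proximal alkene carbon (ring atoms: carbene carbon, carbonyl carbon, ester oxygen, CH2, alkene CH), and the three-membered ring closes in the same event when it bonds to the distal benzylic carbon. C5 is set by the chiral ligands, which select the alkene face. C1 follows from C5 because the three-atom tether allows only the cis-fused bicycle, and C6 follows from the E geometry because the addition is stereospecific and places ring A exo, trans to the lactone CH2. The step needs intramolecular addition to win over carbene dimerisation, which slow addition and the short tether secure, and it needs face selectivity, which the catalyst supplies; the 4-alkoxy group makes the styrene more nucleophilic and so favours the addition.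

Step 6
Reactants: 9 (1S,5R,6R)-6-(4-benzyloxy-3-methoxyphenyl)-3-oxabicyclo[3.1.0]hexan-2-one
Product: 10 (4R)-4-[(R)-(4-benzyloxy-3-methoxyphenyl)(hydroxy)methyl]oxolan-2-one
Conditions: Sc(OTf)3 (10 mol%), 1,4-dioxane/H2O, 0 °C → rt
Reagents that add atoms: water, O
Why: Proposed new method: the C1–C6 bond of 9 carries the ring A donor on C6 and the lactone carbonyl on C1 and lies almost parallel to the carbonyl π* orbital, so coordination of Sc(OTf)3 to the carbonyl should polarise this bond and let water attack C6 from the rear in a loose SN2 transition state, with inversion to the R carbinol and protonation of the enolate at the future C4, and the closest known reaction type is the Lewis-acid-catalysed SN2-type opening of 2-arylcyclopropane-1,1-dicarboxylates by alcohols and other heteroatom nucleophiles with inversion, beyond which this step goes by relying on a single carbonyl acceptor and on water. The bridgehead C5 of 9 is not touched and becomes C4 (R) of lactone 10.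

Step 7
Reactants: 10 (4R)-4-[(R)-(4-benzyloxy-3-methoxyphenyl)(hydroxy)methyl]oxolan-2-one
Product: 11 (4R)-4-[(R)-(4-benzyloxy-3-methoxyphenyl)(triisopropylsilyloxy)methyl]oxolan-2-one
Conditions: iPr3SiOTf, 2,6-lutidine, CH2Cl2, −40 → 0 °C
Reagents that add atoms: triisopropylsilyl triflate, CC(C)[Si](C(C)C)(C(C)C)OS(=O)(=O)C(F)(F)F
Why: Silyl ether formation with a silyl triflate and a hindered pyridine base. The bulky triisopropylsilyl group is chosen because it resists migration to a primary alkoxide in steps 10 and 11 and shields one face of the enolate in step 9.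

Step 8
Reactants: 12 4-benzyloxy-3-methoxybenzyl alcohol
Product: 13 4-benzyloxy-3-methoxybenzyl bromide
Conditions: PBr3, Et2O, 0 °C
Reagents that add atoms: phosphorus tribromide, BrP(Br)Br
Why: Conversion of a benzylic alcohol into its bromide with PBr3; the electron-rich bromide is used at once without storage.

Step 9
Reactants: 11 (4R)-4-[(R)-(4-benzyloxy-3-methoxyphenyl)(triisopropylsilyloxy)methyl]oxolan-2-one; 13 4-benzyloxy-3-methoxybenzyl bromide
Product: 15 (3R,4R)-3-(4-benzyloxy-3-methoxybenzyl)-4-[(R)-(4-benzyloxy-3-methoxyphenyl)(triisopropylsilyloxy)methyl]oxolan-2-one, via lithium enolate 14 (not isolated)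
Conditions: LiN(SiMe3)2, THF, −78 °C; then 13, DMPU, −78 → −40 °C
Reagents that add atoms: none
Why: Alkylation of a γ-butyrolactone lithium enolate: the bromide approaches the lactone α-carbon from the face opposite the bulky neighbouring substituent, which sets the trans relationship (3R of 15, C4 of the target) that is also thermodynamically preferred. The β-carbon and the silylated carbinol carbon carry no acidic hydrogen and keep their configuration.

Step 10
Reactants: 15 (3R,4R)-3-(4-benzyloxy-3-methoxybenzyl)-4-[(R)-(4-benzyloxy-3-methoxyphenyl)(triisopropylsilyloxy)methyl]oxolan-2-one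
Product: 16 (2R,3R)-2-(4-benzyloxy-3-methoxybenzyl)-3-[(R)-(4-benzyloxy-3-methoxyphenyl)(triisopropylsilyloxy)methyl]butane-1,4-diol
Conditions: LiAlH4, THF, 0 °C; aq. potassium sodium tartrate
Reagents that add atoms: none
Why: Hydride reduction of the lactone to the 1,4-diol; the aryl benzyl ethers and the hindered silyl ether are inert to LiAlH4 at 0 °C and no stereocentre is involved.

Step 11
Reactants: 16 (2R,3R)-2-(4-benzyloxy-3-methoxybenzyl)-3-[(R)-(4-benzyloxy-3-methoxyphenyl)(triisopropylsilyloxy)methyl]butane-1,4-diol
Product: 17 {(R)-(4-benzyloxy-3-methoxyphenyl)[(3R,4R)-4-(4-benzyloxy-3-methoxybenzyl)oxolan-3-yl]methoxy}triisopropylsilane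
Conditions: PPh3, DIAD, THF, 0 °C → rt
Reagents that add atoms: none
Why: Mitsunobu cyclodehydration: one primary hydroxyl is activated on phosphorus and displaced by the other in a 5-exo-tet closure, and since both hydroxyls are primary either mode of activation gives the same oxolane. The conditions are neutral, so the silyl ether stays in place and no stereocentre is touched.

Step 12
Reactants: 17 {(R)-(4-benzyloxy-3-methoxyphenyl)[(3R,4R)-4-(4-benzyloxy-3-methoxybenzyl)oxolan-3-yl]methoxy}triisopropylsilane
Product: 18 (R)-(4-benzyloxy-3-methoxyphenyl)[(3R,4R)-4-(4-benzyloxy-3-methoxybenzyl)oxolan-3-yl]methanol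
Conditions: Bu4NF, THF, rt → 40 °C
Reagents that add atoms: none
Why: Fluoride cleavage of the silyl ether; the non-acidic conditions avoid ionisation of the electron-rich benzylic position, so the carbinol keeps its R configuration.

Step 13
Reactants: 18 (R)-(4-benzyloxy-3-methoxyphenyl)[(3R,4R)-4-(4-benzyloxy-3-methoxybenzyl)oxolan-3-yl]methanol
Product: 19 (R)-(4-hydroxy-3-methoxyphenyl)[(3R,4R)-4-(4-hydroxy-3-methoxybenzyl)oxolan-3-yl]methanol
Conditions: H2 (1 atm), Pd/C, EtOAc, rt
Reagents that add atoms: none
Why: Hydrogenolysis of the two aryl benzyl ethers over Pd/C under neutral conditions; phenol O-debenzylation is much faster than cleavage of a secondary benzylic alcohol when no acid is present. The product is isolated by filtration and evaporation, so the para-hydroxybenzylic alcohol meets neither acid nor base.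

## Compound list

1 | (E)-ferulic acid, (E)-3-(4-hydroxy-3-methoxyphenyl)prop-2-enoic acid | COc1cc(/C=C/C(=O)O)ccc1O | starting material
2 | benzyl bromide | BrCc1ccccc1 | starting material
3 | benzyl (E)-3-(4-benzyloxy-3-methoxyphenyl)prop-2-enoate | COc1cc(/C=C/C(=O)OCc2ccccc2)ccc1OCc1ccccc1 | intermediate
4 | (E)-3-(4-benzyloxy-3-methoxyphenyl)prop-2-en-1-ol | COc1cc(/C=C/CO)ccc1OCc1ccccc1 | intermediate
5 | bromoacetyl bromide | BrCC(=O)Br | starting material
6 | (E)-3-(4-benzyloxy-3-methoxyphenyl)prop-2-enyl bromoacetate | COc1cc(/C=C/COC(=O)CBr)ccc1OCc1ccccc1 | intermediate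
7 | (E)-3-(4-benzyloxy-3-methoxyphenyl)prop-2-enyl 2-[1,2-bis(4-methylphenylsulfonyl)hydrazinyl]acetate (formed in the flask, not isolated) | COc1cc(/C=C/COC(=O)CN(NS(=O)(=O)c2ccc(C)cc2)S(=O)(=O)c2ccc(C)cc2)ccc1OCc1ccccc1 | intermediate
8 | (E)-3-(4-benzyloxy-3-methoxyphenyl)prop-2-enyl diazoacetate | [N-]=[N+]=CC(=O)OC/C=C/c1ccc(OCc2ccccc2)c(OC)c1 | intermediate
9 | (1S,5R,6R)-6-(4-benzyloxy-3-methoxyphenyl)-3-oxabicyclo[3.1.0]hexan-2-one, ring A exo | O=C1OC[C@@H]2[C@@H](c3ccc(OCc4ccccc4)c(OC)c3)[C@H]12 | intermediate
10 | (4R)-4-[(R)-(4-benzyloxy-3-methoxyphenyl)(hydroxy)methyl]oxolan-2-one | O=C1C[C@H](CO1)[C@@H](O)c1ccc(OCc2ccccc2)c(OC)c1 | intermediate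
11 | (4R)-4-[(R)-(4-benzyloxy-3-methoxyphenyl)(triisopropylsilyloxy)methyl]oxolan-2-one | O=C1C[C@H](CO1)[C@@H](O[Si](C(C)C)(C(C)C)C(C)C)c1ccc(OCc2ccccc2)c(OC)c1 | intermediate
12 | 4-benzyloxy-3-methoxybenzyl alcohol | COc1cc(CO)ccc1OCc1ccccc1 | starting material
13 | 4-benzyloxy-3-methoxybenzyl bromide | COc1cc(CBr)ccc1OCc1ccccc1 | intermediate
14 | lithium enolate of 11, lithium (4R)-4-[(R)-(4-benzyloxy-3-methoxyphenyl)(triisopropylsilyloxy)methyl]-4,5-dihydrofuran-2-olate (formed in the flask, not isolated) | [Li+].[O-]C1=C[C@H](CO1)[C@@H](O[Si](C(C)C)(C(C)C)C(C)C)c1ccc(OCc2ccccc2)c(OC)c1 | intermediate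
15 | (3R,4R)-3-(4-benzyloxy-3-methoxybenzyl)-4-[(R)-(4-benzyloxy-3-methoxyphenyl)(triisopropylsilyloxy)methyl]oxolan-2-one | O=C1[C@H](Cc2ccc(OCc3ccccc3)c(OC)c2)[C@H](CO1)[C@@H](O[Si](C(C)C)(C(C)C)C(C)C)c1ccc(OCc2ccccc2)c(OC)c1 | intermediate
16 | (2R,3R)-2-(4-benzyloxy-3-methoxybenzyl)-3-[(R)-(4-benzyloxy-3-methoxyphenyl)(triisopropylsilyloxy)methyl]butane-1,4-diol | OC[C@H](Cc1ccc(OCc2ccccc2)c(OC)c1)[C@H](CO)[C@@H](O[Si](C(C)C)(C(C)C)C(C)C)c1ccc(OCc2ccccc2)c(OC)c1 | intermediate
17 | {(R)-(4-benzyloxy-3-methoxyphenyl)[(3R,4R)-4-(4-benzyloxy-3-methoxybenzyl)oxolan-3-yl]methoxy}triisopropylsilane | COc1cc(C[C@H]2COC[C@@H]2[C@@H](O[Si](C(C)C)(C(C)C)C(C)C)c2ccc(OCc3ccccc3)c(OC)c2)ccc1OCc1ccccc1 | intermediate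
18 | (R)-(4-benzyloxy-3-methoxyphenyl)[(3R,4R)-4-(4-benzyloxy-3-methoxybenzyl)oxolan-3-yl]methanol | COc1cc(C[C@H]2COC[C@@H]2[C@@H](O)c2ccc(OCc3ccccc3)c(OC)c2)ccc1OCc1ccccc1 | intermediate
19 | (R)-(4-hydroxy-3-methoxyphenyl)[(3R,4R)-4-(4-hydroxy-3-methoxybenzyl)oxolan-3-yl]methanol | COc1cc(C[C@H]2COC[C@@H]2[C@@H](O)c2ccc(O)c(OC)c2)ccc1O | target

## Step count and least certain steps

Total step count: 13. Longest linear sequence: 12 steps (steps 1 to 7 and 9 to 13, from 1 to 19); step 8 is a one-step branch.

Step 6 (Proposed new method).
- What may go wrong: the C1–C6 bond may ionise to a free, ring-A-stabilised benzylic cation before water arrives, or the product carbinol may re-ionise under the Lewis acid. Either would erode the inversion and could lead on to translactonisation through capture by the lactone carbonyl oxygen. Acyl migration of the lactone onto the newly freed carbinol oxygen is a further risk while the hydroxyl is uncapped. The singly activated cyclopropane may also be too unreactive towards a mild Lewis acid.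
- Fallback, by known chemistry, from 9 back to 10: the ring is opened without any stereochemical demand by proton-acid solvolysis (catalytic TfOH, aqueous acetone, 0 °C). This is the known acid-promoted opening of electron-rich arylcyclopropyl carbonyl compounds through the benzylic cation. It should give (4R)-4-[(4-benzyloxy-3-methoxyphenyl)(hydroxy)methyl]oxolan-2-one F1 as a mixture of carbinol epimers. A NaHCO3-buffered Dess–Martin oxidation converges both epimers on (4R)-4-(4-benzyloxy-3-methoxybenzoyl)oxolan-2-one F2. A CBS reduction with (S)-2-methyl-CBS-oxazaborolidine and BH3·SMe2 at low temperature then sets the R carbinol of 10 under reagent control, with the aryl group as the large substituent. The buffered oxidation and the cold, non-basic reduction are chosen so that the centre next to the ketone does not enolise.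

Step 5 (key step).
- What may go wrong: face selectivity may be eroded, because the more nucleophilic 4-alkoxystyrene reacts through an earlier, less catalyst-controlled transition state. Carbene dimerisation may compete if the diazo ester accumulates.
- Fallback from 8 back to 9, replacing catalyst control by resolution: decomposition of 8 with the achiral divalent-rhodium carboxylate Rh2(OAc)4 gives racemic exo-6-(4-benzyloxy-3-methoxyphenyl)-3-oxabicyclo[3.1.0]hexan-2-one F3. Aqueous LiOH opens the lactone to racemic lithium (1S*,2R*,3R*)-3-(4-benzyloxy-3-methoxyphenyl)-2-(hydroxymethyl)cyclopropane-1-carboxylate F4. Exchange with 1-phenylethylammonium chloride (whichever enantiomer makes the wanted salt the less soluble one) and fractional crystallisation give 1-phenylethylammonium (1S,2R,3R)-3-(4-benzyloxy-3-methoxyphenyl)-2-(hydroxymethyl)cyclopropane-1-carboxylate F5. Brief acidification in the cold releases the cis-hydroxy acid, which relactonises to 9.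

Step 9.
- What may go wrong: proton transfer between product and unreacted enolate would lead to a second benzylation and to partial loss of the trans selectivity.
- Fallback from 11 and 12 back to 15, by condensation and reduction in place of alkylation: MnO2 oxidises 12 to 4-benzyloxy-3-methoxybenzaldehyde F6. Aldol addition of lithium enolate 14 to F6 gives the β-hydroxy lactones (4R)-3-[(4-benzyloxy-3-methoxyphenyl)(hydroxy)methyl]-4-[(R)-(4-benzyloxy-3-methoxyphenyl)(triisopropylsilyloxy)methyl]oxolan-2-one F7 as a diastereomer mixture. MsCl and Et3N convert these into the mesylates (4R)-3-[(4-benzyloxy-3-methoxyphenyl)(methylsulfonyloxy)methyl]-4-[(R)-(4-benzyloxy-3-methoxyphenyl)(triisopropylsilyloxy)methyl]oxolan-2-one F8, and DBU eliminates methanesulfonic acid to give (4R)-3-[(E)-4-benzyloxy-3-methoxybenzylidene]-4-[(R)-(4-benzyloxy-3-methoxyphenyl)(triisopropylsilyloxy)methyl]oxolan-2-one F9, which cannot be alkylated twice. Conjugate reduction with LiBH(sBu)3 followed by base equilibration (DBU) of the α-centre delivers the thermodynamically preferred trans lactone 15.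

Step 13.
- What may go wrong: the benzylic C–O bond of the free carbinol may be hydrogenolysed alongside the O-debenzylation, helped by the electron-rich ring and by traces of acid on the catalyst.
- Fallback from 17 back to 19, with the order of unmasking reversed: hydrogenolysis of 17 (H2, Pd/C, EtOAc) while the benzylic oxygen is still shielded by the bulky silyl group gives 4-{[(3R,4R)-4-[(R)-(4-hydroxy-3-methoxyphenyl)(triisopropylsilyloxy)methyl]oxolan-3-yl]methyl}-2-methoxyphenol F10. Acetic-acid-buffered Bu4NF in THF then removes the silyl group to give 19.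

## Further compounds

F1 | step 6 | (4R)-4-[(4-benzyloxy-3-methoxyphenyl)(hydroxy)methyl]oxolan-2-one, mixture of carbinol epimers | O=C1C[C@H](CO1)C(O)c1ccc(OCc2ccccc2)c(OC)c1
F2 | step 6 | (4R)-4-(4-benzyloxy-3-methoxybenzoyl)oxolan-2-one | O=C1C[C@H](CO1)C(=O)c1ccc(OCc2ccccc2)c(OC)c1
F3 | step 5 | racemic exo-6-(4-benzyloxy-3-methoxyphenyl)-3-oxabicyclo[3.1.0]hexan-2-one (relative configuration shown) | O=C1OC[C@@H]2[C@@H](c3ccc(OCc4ccccc4)c(OC)c3)[C@H]12
F4 | step 5 | racemic lithium (1S*,2R*,3R*)-3-(4-benzyloxy-3-methoxyphenyl)-2-(hydroxymethyl)cyclopropane-1-carboxylate (relative configuration shown) | [Li+].OC[C@@H]1[C@@H](c2ccc(OCc3ccccc3)c(OC)c2)[C@@H]1C(=O)[O-]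
F5 | step 5 | 1-phenylethylammonium (1S,2R,3R)-3-(4-benzyloxy-3-methoxyphenyl)-2-(hydroxymethyl)cyclopropane-1-carboxylate (one enantiomer of the amine, hand not shown) | OC[C@@H]1[C@@H](c2ccc(OCc3ccccc3)c(OC)c2)[C@@H]1C(=O)[O-].CC([NH3+])c1ccccc1
F6 | step 9 | 4-benzyloxy-3-methoxybenzaldehyde | COc1cc(C=O)ccc1OCc1ccccc1
F7 | step 9 | (4R)-3-[(4-benzyloxy-3-methoxyphenyl)(hydroxy)methyl]-4-[(R)-(4-benzyloxy-3-methoxyphenyl)(triisopropylsilyloxy)methyl]oxolan-2-one, diastereomer mixture | O=C1C(C(O)c2ccc(OCc3ccccc3)c(OC)c2)[C@H](CO1)[C@@H](O[Si](C(C)C)(C(C)C)C(C)C)c1ccc(OCc2ccccc2)c(OC)c1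
F8 | step 9 | (4R)-3-[(4-benzyloxy-3-methoxyphenyl)(methylsulfonyloxy)methyl]-4-[(R)-(4-benzyloxy-3-methoxyphenyl)(triisopropylsilyloxy)methyl]oxolan-2-one, diastereomer mixture | O=C1C(C(OS(C)(=O)=O)c2ccc(OCc3ccccc3)c(OC)c2)[C@H](CO1)[C@@H](O[Si](C(C)C)(C(C)C)C(C)C)c1ccc(OCc2ccccc2)c(OC)c1
F9 | step 9 | (4R)-3-[(E)-4-benzyloxy-3-methoxybenzylidene]-4-[(R)-(4-benzyloxy-3-methoxyphenyl)(triisopropylsilyloxy)methyl]oxolan-2-one | O=C1/C(=C/c2ccc(OCc3ccccc3)c(OC)c2)[C@H](CO1)[C@@H](O[Si](C(C)C)(C(C)C)C(C)C)c1ccc(OCc2ccccc2)c(OC)c1
F10 | step 13 | 4-{[(3R,4R)-4-[(R)-(4-hydroxy-3-methoxyphenyl)(triisopropylsilyloxy)methyl]oxolan-3-yl]methyl}-2-methoxyphenol | COc1cc(C[C@H]2COC[C@@H]2[C@@H](O[Si](C(C)C)(C(C)C)C(C)C)c2ccc(O)c(OC)c2)ccc1O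
A1 | alternative 1 | 3,4-trans-4,5-trans-3-(4-benzyloxy-3-methoxybenzyl)-4-[2-(4-benzyloxy-3-methoxyphenyl)-1,3-dithian-2-yl]-5-[(1R,2S,5R)-menthyloxy]oxolan-2-one | COc1cc(C[C@H]2C(=O)O[C@@H](O[C@@H]3C[C@H](C)CC[C@H]3C(C)C)[C@@H]2C2(c3ccc(OCc4ccccc4)c(OC)c3)SCCCS2)ccc1OCc1ccccc1
A2 | alternative 1 | (5R)-5-[(1R,2S,5R)-menthyloxy]furan-2(5H)-one | O=C1O[C@@H](O[C@@H]2C[C@H](C)CC[C@H]2C(C)C)C=C1
A3 | alternative 1 | 2-(4-benzyloxy-3-methoxyphenyl)-1,3-dithiane | COc1cc(C2SCCCS2)ccc1OCc1ccccc1
A4 | alternative 2 | tert-butyl{(R)-(4-benzyloxy-3-methoxyphenyl)[(3R,4R)-4-(4-benzyloxy-3-methoxybenzyl)oxolan-3-yl]methoxy}dimethylsilane | COc1cc(C[C@H]2COC[C@@H]2[C@@H](O[Si](C)(C)C(C)(C)C)c2ccc(OCc3ccccc3)c(OC)c2)ccc1OCc1ccccc1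
A5 | alternative 2 | (phenylselanyl)methyl ether of (E)-2-[(R)-(4-benzyloxy-3-methoxyphenyl)(tert-butyldimethylsilyloxy)methyl]-4-(4-benzyloxy-3-methoxyphenyl)but-3-en-1-ol, configured as in A4 | COc1cc(/C=C/[C@H](COC[Se]c2ccccc2)[C@@H](O[Si](C)(C)C(C)(C)C)c2ccc(OCc3ccccc3)c(OC)c2)ccc1OCc1ccccc1
A6 | alternative 3 | 4-benzyl-3-[(3R,4R)-4-(4-benzyloxy-3-methoxybenzyl)oxolane-3-carbonyl]oxazolidin-2-one | COc1cc(C[C@H]2COC[C@@H]2C(=O)N2C(Cc3ccccc3)COC2=O)ccc1OCc1ccccc1
A7 | alternative 3 | 4-benzyl-3-[(E)-4-(4-benzyloxy-3-methoxyphenyl)but-2-enoyl]oxazolidin-2-one (one enantiomer; the structures of A6 and A7 do not show the hand of the auxiliary) | COc1cc(C/C=C/C(=O)N2C(Cc3ccccc3)COC2=O)ccc1OCc1ccccc1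
A8 | alternative 3 | chloromethyl (trimethylsilyl)methyl ether | C[Si](C)(C)COCCl
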